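**Plan**
- Retrosynthesis: after the benzyl ethers and pivalates, the bonds C2u–ring B and C2l–ring E are cut together, leaving a bis-chroman core (rings A/C and D/F) and one arylzinc reagent. The core is then cut through ring F (C3l–C4l, O1l–C2l), through ring C (C3u–C4u, O1u–C2u) and at C4u–C6 of ring D.
- Forward: rings A and D both come from 2,4,6-trihydroxybenzaldehyde and are joined by an aryllithium addition. Ring C closes by an amine-catalysed o-quinone methide annulation with a silyloxyacetaldehyde. The freed ring D phenol is formylated ortho and reduced, ring F closes by the same annulation, and rings B and E enter last.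
- Enabling feature: rings B and E are the same aryl group on the two acetal-level carbons C2u and C2l, each trans to the oxygen on the adjacent C3, so one arylzinc reagent can be delivered twice under control by the C3 esters.
- Stereochemistry: C3u, C4u and C3l come from the (R)-prolinol silyl ether catalyst (C4u trans to C3u); C2u and C2l come from participation of the C3 pivalates.

Key step: step 18

Remark: flavan numbering is used (u = upper unit, rings A, C, B; l = lower unit, rings D, F, E). C2u and C2l are epimeric mixtures until step 18 and are drawn without configuration. The CIP label of C4u switches between R and S with the substitution of ring D, although its geometry is fixed from step 7 on. Compound 10 and the catalyst are taken as commercial.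

Step 1
Reactants: 1 2,4,6-trihydroxybenzaldehyde
Product: 2 2,4-bis(benzyloxy)-6-hydroxybenzaldehyde
Conditions: BnBr (2.1 equiv), K2CO3, DMF, 0 °C to rt
Reagents that add atoms: benzyl bromide, BrCc1ccccc1
Why: Williamson etherification in which the hydroxyl hydrogen-bonded to the formyl oxygen is the least reactive and should stay free, a known selectivity for this aldehyde.

Step 2
Reactants: 1 2,4,6-trihydroxybenzaldehyde
Product: 3 2,6-dihydroxy-4-(prop-2-en-1-yloxy)benzaldehyde
Conditions: allyl bromide (1.0 equiv), KHCO3, DMF, 40 °C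
Reagents that add atoms: allyl bromide, C=CCBr
Why: Williamson etherification under a weak base, in which the 4-hydroxyl (para to the formyl group and not hydrogen-bonded) is the most acidic and should react first, as in known mono-O-alkylations of phloroglucinol aldehydes and ketones.

Step 3
Reactants: 3 2,6-dihydroxy-4-(prop-2-en-1-yloxy)benzaldehyde
Product: 4 2,6-bis(benzyloxy)-4-(prop-2-en-1-yloxy)benzaldehyde
Conditions: BnBr (2.5 equiv), K2CO3, DMF, 70 °C
Reagents that add atoms: benzyl bromide, BrCc1ccccc1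
Why: forcing Williamson etherification of the two hydrogen-bonded ortho hydroxyls, which leaves the unique para oxygen as the allyl ether.

Step 4
Reactants: 4 2,6-bis(benzyloxy)-4-(prop-2-en-1-yloxy)benzaldehyde
Product: 5 2,6-bis(benzyloxy)-4-(prop-2-en-1-yloxy)benzoic acid
Conditions: NaClO2, NaH2PO4, 2-methyl-2-butene (excess), t-BuOH/THF/H2O, 0 °C to rt
Reagents that add atoms: sodium chlorite, [Na+].[O-]Cl=O
Why: Pinnick oxidation, with the alkene scavenger removing hypochlorous acid before it can attack the electron-rich ring or the allyl group.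

Step 5
Reactants: 5 2,6-bis(benzyloxy)-4-(prop-2-en-1-yloxy)benzoic acid
Product: 6 1,3-bis(benzyloxy)-2-bromo-5-(prop-2-en-1-yloxy)benzene
Conditions: N-bromosuccinimide (1.05 equiv), LiOAc (10 mol%), MeCN, 0 °C to rt, dark
Reagents that add atoms: N-bromosuccinimide, O=C1CCC(=O)N1Br
Why: Hunsdiecker-type ipso-bromodecarboxylation of an electron-rich benzoic acid, which fixes bromine between the two benzyloxy groups and para to the allyloxy group, a position direct bromination of the triether would not select.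

Step 6
Reactants: 6 1,3-bis(benzyloxy)-2-bromo-5-(prop-2-en-1-yloxy)benzene; 2 2,4-bis(benzyloxy)-6-hydroxybenzaldehyde
Product: 9 rac-[2,4-bis(benzyloxy)-6-hydroxyphenyl][2,6-bis(benzyloxy)-4-(prop-2-en-1-yloxy)phenyl]methanol, via aryllithium 7 (not isolated), via sodium phenolate 8 (not isolated)
Conditions: 6, n-BuLi, THF, −78 °C; 2, NaH, THF, 0 °C; combine at −78 °C, warm to 0 °C; aq. NH4Cl; product used without delay
Reagents that add atoms: none
Why: bromine–lithium exchange gives 7, which adds 1,2 to the formyl group of 8 (the phenol is carried as its sodium salt so that one equivalent of 7 suffices); the new carbinol centre is racemic and is destroyed in step 7.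

Step 7
Reactants: 9 rac-[2,4-bis(benzyloxy)-6-hydroxyphenyl][2,6-bis(benzyloxy)-4-(prop-2-en-1-yloxy)phenyl]methanol; 10 (tert-butyldimethylsilyloxy)acetaldehyde
Product: 12 (3S,4R)-5,7-bis(benzyloxy)-4-[2,6-bis(benzyloxy)-4-(prop-2-en-1-yloxy)phenyl]-3-[(tert-butyldimethylsilyl)oxy]chroman-2-ol (3,4-trans; C2 epimers), via o-quinone methide 11 (not isolated)
Conditions: 10 (3 equiv), (R)-2-[diphenyl(trimethylsilyloxy)methyl]pyrrolidine (20 mol%), PhCO2H (20 mol%), CH2Cl2, 0 °C to rt
Reagents that add atoms: none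
Why: acid-promoted dehydration of 9 gives o-quinone methide 11 (in equilibrium with its diarylcarbenium ion), to which the E-enamine of 10 adds in a secondary-amine-catalysed Michael addition/hemiacetalisation (formal [4+2] annulation of an aldehyde with an o-quinone methide); the diphenyl(silyloxy)methyl group of the (R)-catalyst shields one enamine face and should set C3u as S, and the endo-type approach of the E-enamine to the E-methide should place the C4u aryl group trans to the C3u silyloxy group, the minor C4 epimer being removed by chromatography.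

Step 8
Reactants: 12 (3S,4R)-lactol
Product: 13 (3S,4R)-5,7-bis(benzyloxy)-4-[2,6-bis(benzyloxy)-4-(prop-2-en-1-yloxy)phenyl]-2,3-bis[(tert-butyldimethylsilyl)oxy]chromane
Conditions: t-BuMe2SiCl, imidazole, 4-(dimethylamino)pyridine (cat.), DMF, rt
Reagents that add atoms: tert-butyldimethylsilyl chloride, CC(C)(C)[Si](C)(C)Cl
Why: silylation of the lactol hydroxyl masks the latent aldehyde as a silyl acetal that tolerates the base, hydride and heat of steps 9 to 11 and leaves with the other silyl groups in step 13.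

Step 9
Reactants: 13 bis-silyl chromane allyl ether
Product: 14 3,5-bis(benzyloxy)-4-{(3S,4R)-5,7-bis(benzyloxy)-2,3-bis[(tert-butyldimethylsilyl)oxy]chroman-4-yl}phenol
Conditions: Pd(PPh3)4 (5 mol%), morpholine, THF, rt
Reagents that add atoms: none
Why: Tsuji–Trost-type allyl transfer to morpholine frees only the ring D oxygen para to C4u under neutral conditions that leave benzyl and silyl ethers untouched.

Step 10
Reactants: 14 ring D phenol
Product: 15 2,4-bis(benzyloxy)-3-{(3S,4S)-5,7-bis(benzyloxy)-2,3-bis[(tert-butyldimethylsilyl)oxy]chroman-4-yl}-6-hydroxybenzaldehyde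
Conditions: MgCl2, Et3N, paraformaldehyde, THF, reflux
Reagents that add atoms: paraformaldehyde (formaldehyde), C=O
Why: magnesium-mediated ortho-formylation (Casnati–Skattebøl) acts only through the magnesium phenoxide of ring D, whose two ortho positions are equivalent and whose para position is blocked, so the future C4l carbon is placed without touching the equally electron-rich ring A.

Step 11
Reactants: 15 ring D salicylaldehyde
Product: 16 3,5-bis(benzyloxy)-4-{(3S,4S)-5,7-bis(benzyloxy)-2,3-bis[(tert-butyldimethylsilyl)oxy]chroman-4-yl}-2-(hydroxymethyl)phenol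
Conditions: NaBH4, THF/MeOH, 0 °C, short reaction time, non-acidic work-up
Reagents that add atoms: none
Why: borohydride reduction of the aldehyde gives the o-hydroxybenzyl alcohol, kept cold and base-washed so that it does not ionise and over-reduce.

Step 12
Reactants: 16 ring D o-hydroxybenzyl alcohol; 10 (tert-butyldimethylsilyloxy)acetaldehyde
Product: 18 (3S,4S)-5,7-bis(benzyloxy)-4-{(3S)-5,7-bis(benzyloxy)-3-[(tert-butyldimethylsilyl)oxy]-2-hydroxychroman-6-yl}-2,3-bis[(tert-butyldimethylsilyl)oxy]chromane, via o-quinone methide 17 (not isolated)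
Conditions: 10 (3 equiv), (R)-2-[diphenyl(trimethylsilyloxy)methyl]pyrrolidine (20 mol%), PhCO2H (20 mol%), CHCl3, rt to 40 °C
Reagents that add atoms: none
Why: the same amine-catalysed o-quinone methide annulation, in which 16 loses water to the unsubstituted methide 17, the enamine of 10 adds to its CH2 terminus with the same facial bias (C3l = S, catalyst control) and the ring D phenol closes ring F on the aldehyde; removal of the minor C3l diastereomer after this second catalyst-controlled step should also raise the enantiomeric purity.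

Step 13
Reactants: 18 tris-silyl bis-chroman lactol
Product: 19 (3S,4S)-5,7-bis(benzyloxy)-4-[(3S)-5,7-bis(benzyloxy)-2,3-dihydroxychroman-6-yl]chromane-2,3-diol
Conditions: HF·pyridine, THF/pyridine, 0 °C to rt
Reagents that add atoms: none
Why: buffered fluoride desilylation removes the silyl acetal and both secondary silyl ethers without the basic conditions that could epimerise the α-hydroxy lactols.

Step 14
Reactants: 19 bis-lactol tetraol
Product: 20 (3S,4S)-5,7-bis(benzyloxy)-4-[(3S)-5,7-bis(benzyloxy)-2,3-bis(pivaloyloxy)chroman-6-yl]chromane-2,3-diyl bis(2,2-dimethylpropanoate)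
Conditions: pivaloyl chloride (excess), 4-(dimethylamino)pyridine, pyridine, 50 °C
Reagents that add atoms: pivaloyl chloride, CC(C)(C)C(Cl)=O
Why: exhaustive acylation gives the donor for step 18 in one operation, with the C3 pivalates as participating groups and the C2 pivalates as leaving groups.

Step 15
Reactants: 21 5-bromo-1,2,3-trimethoxybenzene
Product: 22 5-bromobenzene-1,2,3-triol
Conditions: BBr3, CH2Cl2, −78 °C to rt; H2O
Reagents that add atoms: none
Why: Lewis-acid cleavage of the three aryl methyl ethers, a standard demethylation.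

Step 16
Reactants: 22 5-bromobenzene-1,2,3-triol
Product: 23 1,2,3-tris(benzyloxy)-5-bromobenzene
Conditions: BnBr (3.3 equiv), K2CO3, DMF (degassed), rt
Reagents that add atoms: benzyl bromide, BrCc1ccccc1
Why: Williamson etherification under exclusion of air, which installs the benzyl ethers needed for the final hydrogenolysis.

Step 17
Reactants: 23 1,2,3-tris(benzyloxy)-5-bromobenzene
Product: 25 3,4,5-tris(benzyloxy)phenylzinc bromide (titrated solution), via aryllithium 24 (not isolated)
Conditions: n-BuLi, THF/toluene, −78 °C; ZnBr2, −78 to 0 °C; solvent exchanged for toluene/n-Bu2O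
Reagents that add atoms: zinc dibromide, Br[Zn]Br
Why: bromine–lithium exchange followed by transmetalation to zinc gives a mild aryl donor whose carbon–zinc bond defines the ring position that will bond to C2.

Step 18
Reactants: 20 bis-chroman tetrapivalate; 25 3,4,5-tris(benzyloxy)phenylzinc bromide
Product: 27 (2R,3S,4S)-5,7-bis(benzyloxy)-4-{(2R,3S)-5,7-bis(benzyloxy)-3-(pivaloyloxy)-2-[3,4,5-tris(benzyloxy)phenyl]chroman-6-yl}-2-[3,4,5-tris(benzyloxy)phenyl]chroman-3-yl 2,2-dimethylpropanoate, via bis(2-bromochroman) 26 (not isolated)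
Conditions: Me3SiBr (2.5 equiv), ZnBr2 (10 mol%), CH2Cl2, 0 °C to rt; concentrate; 25 (5 equiv), toluene/n-Bu2O, 0 to 40 °C
Reagents that add atoms: none
Why: Proposed new method: Me3SiBr with catalytic ZnBr2 should exchange the two anomeric pivalates of 20 for bromide (26), and zinc-assisted ionisation of each C2–Br bond then gives an aryloxy-stabilised oxocarbenium ion that the carbonyl oxygen of the adjacent C3 pivalate traps as a cis-fused 1,3-dioxolan-2-ylium ion, to which 25 delivers its ipso carbon at C2 from the opposite face. The closest known reaction type is the catalyst-free C-arylation of 2-O-pivaloyl glycosyl bromides with arylzinc reagents used to make C-aryl glycosides; the extension proposed is from a pyranosyl donor to a chroman-2-yl (aryl acetal) donor and to two such sites in one molecule. No ring is closed; the two skeletal bonds C2u–ring B and C2l–ring E are formed in one operation. Each new stereocentre is controlled by its own neighbour, C2u by the C3u pivalate and C2l by the C3l pivalate, so both units should become 2,3-trans whatever the anomeric composition of 20. The step needs trans facial selectivity and ipso regioselectivity on the pyrogallol ring: the dioxolanylium ion blocks the cis face, the tert-butyl group shields the acyloxonium carbon from aryl attack, and the carbon–zinc bond fixes the bonding position, which a Friedel–Crafts reaction of a pyrogallol triether would not. The ten benzyl ethers and the C4u–C6 bond see only mild zinc Lewis acids in an aprotic medium, and no benzylic C2 cation or quinone methide of the pyrogallol rings is formed.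

Step 19
Reactants: 27 deca-O-benzyl dimer 3,3'-dipivalate
Product: 28 deca-O-benzyl derivative of the target
Conditions: i-Bu2AlH (6 equiv), CH2Cl2, −78 °C; aq. potassium sodium tartrate
Reagents that add atoms: none
Why: reductive ester cleavage removes both hindered pivalates without base, so the C2 and C3 centres of the flavan units cannot epimerise.

Step 20
Reactants: 28 deca-O-benzyl derivative of the target
Product: 29 CNP0286965.2
Conditions: H2 (1 atm), Pd(OH)2/C, THF/MeOH/H2O, rt; filtration and freeze-drying under argon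
Reagents that add atoms: none
Why: catalytic hydrogenolysis of the ten benzyl ethers under neutral conditions, the standard final step for benzylated proanthocyanidins, with air excluded because of the pyrogallol rings.

**Compound list**
1 | 2,4,6-trihydroxybenzaldehyde | O=Cc1c(O)cc(O)cc1O | starting material
2 | 2,4-bis(benzyloxy)-6-hydroxybenzaldehyde | O=Cc1c(O)cc(OCc2ccccc2)cc1OCc1ccccc1 | intermediate
3 | 2,6-dihydroxy-4-(prop-2-en-1-yloxy)benzaldehyde | O=Cc1c(O)cc(OCC=C)cc1O | intermediate
4 | 2,6-bis(benzyloxy)-4-(prop-2-en-1-yloxy)benzaldehyde | O=Cc1c(OCc2ccccc2)cc(OCC=C)cc1OCc1ccccc1 | intermediate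
5 | 2,6-bis(benzyloxy)-4-(prop-2-en-1-yloxy)benzoic acid | OC(=O)c1c(OCc2ccccc2)cc(OCC=C)cc1OCc1ccccc1 | intermediate
6 | 1,3-bis(benzyloxy)-2-bromo-5-(prop-2-en-1-yloxy)benzene | Brc1c(OCc2ccccc2)cc(OCC=C)cc1OCc1ccccc1 | intermediate
7 | [2,6-bis(benzyloxy)-4-(prop-2-en-1-yloxy)phenyl]lithium | [Li]c1c(OCc2ccccc2)cc(OCC=C)cc1OCc1ccccc1 | intermediate (not isolated)
8 | sodium 3,5-bis(benzyloxy)-2-formylphenolate | [Na+].[O-]c1cc(OCc2ccccc2)cc(OCc2ccccc2)c1C=O | intermediate (not isolated)
9 | rac-[2,4-bis(benzyloxy)-6-hydroxyphenyl][2,6-bis(benzyloxy)-4-(prop-2-en-1-yloxy)phenyl]methanol | OC(c1c(O)cc(OCc2ccccc2)cc1OCc1ccccc1)c1c(OCc2ccccc2)cc(OCC=C)cc1OCc1ccccc1 | intermediate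
10 | (tert-butyldimethylsilyloxy)acetaldehyde | CC(C)(C)[Si](C)(C)OCC=O | starting material
11 | 3,5-bis(benzyloxy)-6-{[2,6-bis(benzyloxy)-4-(prop-2-en-1-yloxy)phenyl]methylidene}cyclohexa-2,4-dien-1-one (o-quinone methide of ring A) | O=C1C=C(OCc2ccccc2)C=C(OCc2ccccc2)C1=Cc1c(OCc2ccccc2)cc(OCC=C)cc1OCc1ccccc1 | intermediate (not isolated)
12 | (3S,4R)-5,7-bis(benzyloxy)-4-[2,6-bis(benzyloxy)-4-(prop-2-en-1-yloxy)phenyl]-3-[(tert-butyldimethylsilyl)oxy]chroman-2-ol, 3,4-trans, both C2 epimers | c1ccccc1COc1cc(OCc3ccccc3)c2c(c1)OC(O)[C@@H](O[Si](C)(C)C(C)(C)C)[C@@H]2c1c(OCc3ccccc3)cc(OCC=C)cc1OCc1ccccc1 | intermediate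
13 | (3S,4R)-5,7-bis(benzyloxy)-4-[2,6-bis(benzyloxy)-4-(prop-2-en-1-yloxy)phenyl]-2,3-bis[(tert-butyldimethylsilyl)oxy]chromane, both C2 epimers | c1ccccc1COc1cc(OCc3ccccc3)c2c(c1)OC(O[Si](C)(C)C(C)(C)C)[C@@H](O[Si](C)(C)C(C)(C)C)[C@@H]2c1c(OCc3ccccc3)cc(OCC=C)cc1OCc1ccccc1 | intermediate
14 | 3,5-bis(benzyloxy)-4-{(3S,4R)-5,7-bis(benzyloxy)-2,3-bis[(tert-butyldimethylsilyl)oxy]chroman-4-yl}phenol | c1ccccc1COc1cc(OCc3ccccc3)c2c(c1)OC(O[Si](C)(C)C(C)(C)C)[C@@H](O[Si](C)(C)C(C)(C)C)[C@@H]2c1c(OCc3ccccc3)cc(O)cc1OCc1ccccc1 | intermediate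
15 | 2,4-bis(benzyloxy)-3-{(3S,4S)-5,7-bis(benzyloxy)-2,3-bis[(tert-butyldimethylsilyl)oxy]chroman-4-yl}-6-hydroxybenzaldehyde | c1ccccc1COc1cc(OCc3ccccc3)c2c(c1)OC(O[Si](C)(C)C(C)(C)C)[C@@H](O[Si](C)(C)C(C)(C)C)[C@@H]2c1c(OCc3ccccc3)c(C=O)c(O)cc1OCc1ccccc1 | intermediate
16 | 3,5-bis(benzyloxy)-4-{(3S,4S)-5,7-bis(benzyloxy)-2,3-bis[(tert-butyldimethylsilyl)oxy]chroman-4-yl}-2-(hydroxymethyl)phenol | c1ccccc1COc1cc(OCc3ccccc3)c2c(c1)OC(O[Si](C)(C)C(C)(C)C)[C@@H](O[Si](C)(C)C(C)(C)C)[C@@H]2c1c(OCc3ccccc3)c(CO)c(O)cc1OCc1ccccc1 | intermediate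
17 | 3,5-bis(benzyloxy)-4-{5,7-bis(benzyloxy)-2,3-bis[(tert-butyldimethylsilyl)oxy]chroman-4-yl}-6-methylidenecyclohexa-2,4-dien-1-one (o-quinone methide of ring D, chromane centres as in 16) | c1ccccc1COc1cc(OCc3ccccc3)c2c(c1)OC(O[Si](C)(C)C(C)(C)C)[C@@H](O[Si](C)(C)C(C)(C)C)[C@@H]2C1=C(OCc3ccccc3)C(=C)C(=O)C=C1OCc1ccccc1 | intermediate (not isolated)
18 | (3S,4S)-5,7-bis(benzyloxy)-4-{(3S)-5,7-bis(benzyloxy)-3-[(tert-butyldimethylsilyl)oxy]-2-hydroxychroman-6-yl}-2,3-bis[(tert-butyldimethylsilyl)oxy]chromane | c1ccccc1COc1cc(OCc3ccccc3)c2c(c1)OC(O[Si](C)(C)C(C)(C)C)[C@@H](O[Si](C)(C)C(C)(C)C)[C@@H]2c1c(OCc3ccccc3)cc2c(c1OCc1ccccc1)C[C@H](O[Si](C)(C)C(C)(C)C)C(O)O2 | intermediate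
19 | (3S,4S)-5,7-bis(benzyloxy)-4-[(3S)-5,7-bis(benzyloxy)-2,3-dihydroxychroman-6-yl]chromane-2,3-diol | c1ccccc1COc1cc(OCc3ccccc3)c2c(c1)OC(O)[C@@H](O)[C@@H]2c1c(OCc3ccccc3)cc2c(c1OCc1ccccc1)C[C@H](O)C(O)O2 | intermediate
20 | (3S,4S)-5,7-bis(benzyloxy)-4-[(3S)-5,7-bis(benzyloxy)-2,3-bis(pivaloyloxy)chroman-6-yl]chromane-2,3-diyl bis(2,2-dimethylpropanoate) | c1ccccc1COc1cc(OCc3ccccc3)c2c(c1)OC(OC(=O)C(C)(C)C)[C@@H](OC(=O)C(C)(C)C)[C@@H]2c1c(OCc3ccccc3)cc2c(c1OCc1ccccc1)C[C@H](OC(=O)C(C)(C)C)C(OC(=O)C(C)(C)C)O2 | intermediate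
21 | 5-bromo-1,2,3-trimethoxybenzene | COc1cc(Br)cc(OC)c1OC | starting material
22 | 5-bromobenzene-1,2,3-triol | Oc1cc(Br)cc(O)c1O | intermediate
23 | 1,2,3-tris(benzyloxy)-5-bromobenzene | Brc1cc(OCc2ccccc2)c(OCc2ccccc2)c(OCc2ccccc2)c1 | intermediate
24 | [3,4,5-tris(benzyloxy)phenyl]lithium | [Li]c1cc(OCc2ccccc2)c(OCc2ccccc2)c(OCc2ccccc2)c1 | intermediate (not isolated)
25 | 3,4,5-tris(benzyloxy)phenylzinc bromide | Br[Zn]c1cc(OCc2ccccc2)c(OCc2ccccc2)c(OCc2ccccc2)c1 | intermediate
26 | (3S,4S)-5,7-bis(benzyloxy)-4-[(3S)-5,7-bis(benzyloxy)-2-bromo-3-(pivaloyloxy)chroman-6-yl]-2-bromochroman-3-yl 2,2-dimethylpropanoate | c1ccccc1COc1cc(OCc3ccccc3)c2c(c1)OC(Br)[C@@H](OC(=O)C(C)(C)C)[C@@H]2c1c(OCc3ccccc3)cc2c(c1OCc1ccccc1)C[C@H](OC(=O)C(C)(C)C)C(Br)O2 | intermediate (not isolated)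
27 | (2R,3S,4S)-5,7-bis(benzyloxy)-4-{(2R,3S)-5,7-bis(benzyloxy)-3-(pivaloyloxy)-2-[3,4,5-tris(benzyloxy)phenyl]chroman-6-yl}-2-[3,4,5-tris(benzyloxy)phenyl]chroman-3-yl 2,2-dimethylpropanoate | c1ccccc1COc1cc(OCc3ccccc3)c2c(c1)O[C@H](c4cc(OCc3ccccc3)c(OCc3ccccc3)c(OCc3ccccc3)c4)[C@@H](OC(=O)C(C)(C)C)[C@@H]2c1c(OCc3ccccc3)cc2c(c1OCc1ccccc1)C[C@H](OC(=O)C(C)(C)C)[C@@H](c1cc(OCc3ccccc3)c(OCc3ccccc3)c(OCc3ccccc3)c1)O2 | intermediate
28 | (2R,3S,4S)-5,7-bis(benzyloxy)-4-{(2R,3S)-5,7-bis(benzyloxy)-3-hydroxy-2-[3,4,5-tris(benzyloxy)phenyl]chroman-6-yl}-2-[3,4,5-tris(benzyloxy)phenyl]chroman-3-ol | c1ccccc1COc1cc(OCc3ccccc3)c2c(c1)O[C@H](c4cc(OCc3ccccc3)c(OCc3ccccc3)c(OCc3ccccc3)c4)[C@@H](O)[C@@H]2c1c(OCc3ccccc3)cc2c(c1OCc1ccccc1)C[C@H](O)[C@@H](c1cc(OCc3ccccc3)c(OCc3ccccc3)c(OCc3ccccc3)c1)O2 | intermediate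
29 | (2R,3S,4R)-2-(3,4,5-trihydroxyphenyl)-4-[(2R,3S)-3,5,7-trihydroxy-2-(3,4,5-trihydroxyphenyl)chroman-6-yl]chromane-3,5,7-triol | Oc1cc(O)c2c(c1)O[C@H](c1cc(O)c(O)c(O)c1)[C@@H](O)[C@@H]2c1c(O)cc2c(c1O)C[C@H](O)[C@@H](c1cc(O)c(O)c(O)c1)O2 | target

**Totals**
Total step count: 20. Longest linear sequence: 16 steps (steps 2 to 14, then 18 to 20).

**Steps most likely to fail**

1. Step 18. The C2 oxocarbenium ions may be lost by elimination to enol esters, the aryl group may transfer to the acyloxonium carbon, or arylation may stop after one site. The fallback uses known chemistry and closes rings C and F at O1–C2 instead of substituting at C2. It sets out from tetraol 19. An excess of 3,4,5-tris(benzyloxy)phenylmagnesium bromide F1 (from 23 and Mg in THF) adds to both lactols in their hydroxy-aldehyde form, under chelation control by the C3 magnesium alkoxides, to give the bis(syn-1,2-diol) hexaol F2 (both new benzylic carbinols S). Triethyl orthoformate with pyridinium p-toluenesulfonate (1,2-dichloroethane, 60 °C) turns each syn-diol into a cyclic orthoester; the neighbouring phenol opens its acyloxonium ion at the benzylic carbon with inversion, the ring closure established for benzylated catechin-type diols, giving the 2,3-trans bis(3-O-formate) F3. K2CO3 in MeOH/THF removes the formates, and the route is rejoined at 28.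

2. Step 7. The enamine may add too slowly to the strongly stabilised, doubly ortho-substituted methide, and the relative configuration of C3u and C4u may be poorly controlled. The fallback is an auxiliary-controlled enolate alkylation that sets out from 9. The glycolate imide (R)-4-benzyl-3-{[(tert-butyldimethylsilyl)oxy]acetyl}-1,3-oxazolidin-2-one F4 (from (R)-4-benzyl-1,3-oxazolidin-2-one, n-BuLi and [(tert-butyldimethylsilyl)oxy]acetyl chloride) is converted into its chlorotitanium enolate (TiCl4, i-Pr2NEt, CH2Cl2, −78 °C). This is alkylated by the diarylcarbenium ion that TiCl4 generates from 9, giving the imide adduct F5 with C3u set by the auxiliary. Warming with 4-(dimethylamino)pyridine lets the ring A phenol displace the auxiliary to give the lactone (3S,4R)-5,7-bis(benzyloxy)-4-[2,6-bis(benzyloxy)-4-(prop-2-en-1-yloxy)phenyl]-3-[(tert-butyldimethylsilyl)oxy]chroman-2-one F6, at which stage C4 epimers are separated. i-Bu2AlH at −78 °C reduces F6 to lactol 12, where the route is rejoined.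

3. Step 5. Bromine may attack a ring C–H position or the allyl double bond instead of the carboxyl-bearing carbon. The fallback reverses the polarity of the ring A/ring D union and sets out from aldehyde 4. Commercial 3,5-bis(benzyloxy)phenol is brominated ortho to the hydroxyl (N-bromosuccinimide, CH2Cl2, −78 °C) to 3,5-bis(benzyloxy)-2-bromophenol F7. NaH and then t-BuLi (THF, −78 °C) convert it into sodium 3,5-bis(benzyloxy)-2-lithiophenolate F8. Its addition to 4 and aqueous NH4Cl work-up give 9, where the route is rejoined; steps 1, 4, 5 and 6 are then not needed.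

Further compounds
F1 | step 18 | 3,4,5-tris(benzyloxy)phenylmagnesium bromide | Br[Mg]c1cc(OCc2ccccc2)c(OCc2ccccc2)c(OCc2ccccc2)c1
F2 | step 18 | bis(syn-1,2-diol) hexaol from double aryl addition to 19 (both benzylic carbinols S, C3u and C3l S) | O[C@@H](c1cc(OCc2ccccc2)c(OCc2ccccc2)c(OCc2ccccc2)c1)[C@@H](O)[C@@H](c1c(O)cc(OCc2ccccc2)cc1OCc1ccccc1)c1c(OCc2ccccc2)cc(O)c(C[C@H](O)[C@H](c2cc(OCc3ccccc3)c(OCc3ccccc3)c(OCc3ccccc3)c2)O)c1OCc1ccccc1
F3 | step 18 | deca-O-benzyl 3,3'-di-O-formate derivative of the target | c1ccccc1COc1cc(OCc3ccccc3)c2c(c1)O[C@H](c4cc(OCc3ccccc3)c(OCc3ccccc3)c(OCc3ccccc3)c4)[C@@H](OC=O)[C@@H]2c1c(OCc3ccccc3)cc2c(c1OCc1ccccc1)C[C@H](OC=O)[C@@H](c1cc(OCc3ccccc3)c(OCc3ccccc3)c(OCc3ccccc3)c1)O2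
F4 | step 7 | (R)-4-benzyl-3-{[(tert-butyldimethylsilyl)oxy]acetyl}-1,3-oxazolidin-2-one | CC(C)(C)[Si](C)(C)OCC(=O)N1[C@H](Cc2ccccc2)COC1=O
F5 | step 7 | (R)-4-benzyl-3-{(2S,3S)-3-[2,4-bis(benzyloxy)-6-hydroxyphenyl]-3-[2,6-bis(benzyloxy)-4-(prop-2-en-1-yloxy)phenyl]-2-[(tert-butyldimethylsilyl)oxy]propanoyl}-1,3-oxazolidin-2-one | O=C1OC[C@@H](Cc2ccccc2)N1C(=O)[C@@H](O[Si](C)(C)C(C)(C)C)[C@@H](c1c(O)cc(OCc2ccccc2)cc1OCc1ccccc1)c1c(OCc2ccccc2)cc(OCC=C)cc1OCc1ccccc1
F6 | step 7 | (3S,4R)-5,7-bis(benzyloxy)-4-[2,6-bis(benzyloxy)-4-(prop-2-en-1-yloxy)phenyl]-3-[(tert-butyldimethylsilyl)oxy]chroman-2-one | c1ccccc1COc1cc(OCc3ccccc3)c2c(c1)OC(=O)[C@@H](O[Si](C)(C)C(C)(C)C)[C@@H]2c1c(OCc3ccccc3)cc(OCC=C)cc1OCc1ccccc1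
F7 | step 5 | 3,5-bis(benzyloxy)-2-bromophenol | Oc1cc(OCc2ccccc2)cc(OCc2ccccc2)c1Br
F8 | step 5 | sodium 3,5-bis(benzyloxy)-2-lithiophenolate | [Na+].[O-]c1cc(OCc2ccccc2)cc(OCc2ccccc2)c1[Li]
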